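The constants used here are those of an exercise, and the outcome is calculated.

In the first minutes of both flasks, E pairs to E2, E2 crystallises as Z, and E also takes dissolved E2 into E.E2, which no longer counts as E2.

- east: E 20 mM; temperature 60 °C; time 50 min
- north: E 20 mM; temperature 75 °C; time 50 min

- which flask leads in amount of E2, in percent of the E charged ("all alike" within 1.5 percentage points) (east / north / all alike)
- how much E2 is there at the end, in percent of the E charged: east
- how much E2 is there at the end, in percent of the E charged: north

- percent here means E units held: one E2 or Z counts as two
- percent here means E units held: one E.E2 counts as three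
- what is said of E2 includes Z
- where a step has two of a species, its rate is k times that concentration squared, and two are used at each turn
- Z is a solid; its amount is given per volume of the solution
- all constants are for 60 °C and move with temperature by the activation energies and enthalpies

    Z ⇌ E2, rate k1*(cs1 - [E2]) while solid is left; crystals form when [E2] > cs1 (cs1 = 0.44 mM, k1 = 0.0099 s⁻¹)
    E + E2 → E.E2 (k2 = 0.073 L mol⁻¹ s⁻¹, Ea2 = 68.0 kJ mol⁻¹)
    E + E ⇌ E2 (K3 = 85 L mol⁻¹, k3 = 0.020 L mol⁻¹ s⁻¹, Ea3 = 51.0 kJ mol⁻¹, ΔH3 = −27.0 kJ mol⁻¹)
    (constants at 60 °C)

You wanted a quick number, so here is my reckoning. In east, pairing alone halves E in 20.8 min, while crystals take up excess E2 within 1.68 min. That is shorter, so [E2] stays near its solubility 0.44 mM and the drain of E into E.E2 is pseudo-first-order, while pairing stays second order in E. I drop the back step of pairing. Call n the elapsed time over the halving time: the share of E left is one over one plus n, which is 29.4% for east.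

Each E.E2 holds 3 E units. Summing the loss against the pairing gives the drain number, a selectivity factor: the share of the charge lost to E.E2 per unit of ln(one plus n), equal to 3 k2 times the solubility over 2 k3 times the charge, 12.0% in east. [E2] also runs above solubility early on. While E pairs, I put that excess at k3 times [E] squared over k1, and summed against the pairing it comes to 3 k2 times the charge over 2 times 2 k1. Dissolved E2 starts from nothing, so by my judgement I take half of that, which adds 5.53% in east.

So east has 20.3% as E.E2 and 50.3% as E2. For north, k3 rises by a factor of 2.2 and k2 by a factor of 2.9, and I hold k1 and the solubility. The halving time becomes 9.42 min and the drain number 15.7%. That leaves 15.9% as E, 44.8% as E.E2 and 39.3% as E2. The leader is east.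

Your forecast says east, with 49.5% in east and 38% in north, on the ground that “Heat speeds the E.E2 drain more than dimer formation”.

The flask gives 50.8% in east and 41.0% in north, so east leads by 9.8 percentage points, against a margin of 1.5 points. At the end, E.E2 stands at 41.7% in north and 20.4% in east.

Now read east at 30 min. The drain number gives 16.3% as E.E2 and 42.8% as E2. The flask shows 15.9% and 44.1%.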